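The dihydropyran ring is cut at C4–C4a and C2–C3 (chroman numbering). This releases C3–C4 as a two-carbon linchpin between a ring carbon of phloroglucinol and the spiro carbon, which is the former carbonyl carbon of (1R,5S)-nopinone. The key step exploits exactly this: C2 is a ketone carbon (a carbene via its tosylhydrazone) and C4a an enol-like carbon. One palladium-catalysed three-component coupling of the hydrazone, vinyl bromide and phloroglucinol makes both C–C bonds and gives a 2-(pinanylidene-ethyl)phloroglucinol. Oxidative oxa-6π ring closure then sets the spiro centre; directed metalation places the isovaleryl group and a Vilsmeier reaction the formyl group.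

Key step: step 2

Remark: (1R,5S)-(+)-nopinone 1 is assumed as the commercial source of the pinane unit; ring positions are given in chroman numbering (C6 and C8 are 6' and 8' in the spiro names), and the C=N and C=C geometries of 2, 7 and 8 are left undefined because they are lost in steps 2 and 3.

Step 1
Reactants: 1 (1R,5S)-(+)-nopinone
Product: 2 nopinone N-tosylhydrazone
Conditions: TsNHNH2 (1.05 equiv), MeOH, 60 °C
Reagents that add atoms: p-toluenesulfonohydrazide, Cc1ccc(cc1)S(=O)(=O)NN
Why: Condensation of a ketone with a sulfonylhydrazide (hydrazone formation) is reliable even for this hindered ketone and leaves both bridgehead stereocentres untouched.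

Step 2
Reactants: 2 nopinone N-tosylhydrazone; 3 phloroglucinol; 4 vinyl bromide
Product: 7 2-[2-((1R,5S)-6,6-dimethylbicyclo[3.1.1]heptan-2-ylidene)ethyl]benzene-1,3,5-triol, via diazoalkane 5 (not isolated), via allylpalladium bromide 6 (not isolated)
Conditions: tris(dibenzylideneacetone)dipalladium Pd2(dba)3 (2.5 mol %), PPh3 (15 mol %), LiOtBu (8 equiv), 3 (3 equiv), 4 (1 M in THF, 1.5 equiv), 1,4-dioxane/DMF, sealed tube, 80 °C
Reagents that add atoms: none
Why: Proposed new method: LiOtBu converts 2 into diazoalkane 5 (Bamford–Stevens), zerovalent palladium inserts into the C–Br bond of 4, the vinylpalladium bromide takes up 5 as a palladium carbene, and 1,2-migration of the vinyl group to the carbene carbon joins the former carbonyl carbon of nopinone to the bromine-bearing vinyl carbon, giving allylpalladium 6. Carbon attack of the phloroglucinolate at the CH2 terminus of 6 then joins the second vinyl carbon to the arene and returns zerovalent palladium. The closest known reaction types are the palladium-catalysed carbenylative allylic amination and alkylation (vinyl halide, diazo compound or N-tosylhydrazone, amine or malonate) and the Tsuji–Trost C-allylation of phloroglucinol, which are merged here with a phenolate as the carbon nucleophile. No ring is closed and no stereocentre is created; the bridgeheads are spectators and the alkene geometry is lost in step 3. The step needs C- over O-allylation, attack at the primary and not the tertiary allyl terminus, mono-allylation, and capture of 6 before β-hydride elimination to the 2-vinylpinene or protonation of 5. These are secured by the soft, fully ionised and threefold-symmetric phloroglucinolate used in excess, by the neopentyl-like shielding of the tertiary terminus, and by the reversibility of O-allylation under palladium.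

Step 3
Reactants: 7 2-[2-((1R,5S)-6,6-dimethylbicyclo[3.1.1]heptan-2-ylidene)ethyl]benzene-1,3,5-triol
Product: 9 (1R,2R,5S)-6,6-dimethylspiro[bicyclo[3.1.1]heptane-2,2'-chromene]-5',7'-diol, via vinyl o-quinone methide 8 (not isolated)
Conditions: DDQ (1.05 equiv), 1,4-dioxane, 20 °C, high dilution
Reagents that add atoms: none
Why: DDQ cyclodehydrogenation of an o-(3,3-dialkylallyl)phenol: hydride abstraction from the benzylic and allylic CH2 gives quinone methide 8, whose oxa-6π-electrocyclisation closes the pyran ring (both flanking hydroxyls are equivalent by symmetry) with the oxygen adding to the exocyclic alkene carbon from the face anti to the gem-dimethyl bridge, the less hindered face of 2-alkylidenepinanes, which sets the spiro centre as in the target.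

Step 4
Reactants: 9 (1R,2R,5S)-6,6-dimethylspiro[bicyclo[3.1.1]heptane-2,2'-chromene]-5',7'-diol
Product: 10 (1R,2R,5S)-6,6-dimethylspiro[bicyclo[3.1.1]heptane-2,2'-chromane]-5',7'-diol
Conditions: H2 (1 atm), 5% Pd/C, EtOAc, 20 °C
Reagents that add atoms: none
Why: Heterogeneous hydrogenation reduces only the styrene-like C3=C4 bond, creates no stereocentre (both carbons become CH2) and removes the π system through which the spiro centre could reopen.

Step 5
Reactants: 10 (1R,2R,5S)-6,6-dimethylspiro[bicyclo[3.1.1]heptane-2,2'-chromane]-5',7'-diol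
Product: 11 (1R,2R,5S)-5',7'-bis(methoxymethoxy)-6,6-dimethylspiro[bicyclo[3.1.1]heptane-2,2'-chromane]
Conditions: MOMCl (2.5 equiv), iPr2NEt (3 equiv), CH2Cl2, 0 to 20 °C
Reagents that add atoms: chloromethyl methyl ether, COCCl
Why: Williamson-type O-alkylation of both phenols masks the acidic protons and installs two strongly coordinating directing groups for the metalation.

Step 6
Reactants: 11 (1R,2R,5S)-5',7'-bis(methoxymethoxy)-6,6-dimethylspiro[bicyclo[3.1.1]heptane-2,2'-chromane]; 12 N-methoxy-N,3-dimethylbutanamide
Product: 15 1-[(1R,2R,5S)-5',7'-bis(methoxymethoxy)-6,6-dimethylspiro[bicyclo[3.1.1]heptane-2,2'-chromane]-6'-yl]-3-methylbutan-1-one, via aryllithium 13 (not isolated), via lithium hemiaminal 14 (not isolated)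
Conditions: n-BuLi (1.2 equiv), THF, 0 °C; then 12, −78 to 20 °C; then H2O
Reagents that add atoms: none
Why: Directed ortho-metalation takes place at C6, the only ring position flanked by two MOM ethers (C8 lies between one MOM ether and the hindered ring oxygen), and acyl substitution on the Weinreb amide stops at the ketone because the chelated tetrahedral adduct 14 survives until the quench.

Step 7
Reactants: 15 1-[(1R,2R,5S)-5',7'-bis(methoxymethoxy)-6,6-dimethylspiro[bicyclo[3.1.1]heptane-2,2'-chromane]-6'-yl]-3-methylbutan-1-one
Product: 16 1-[(1R,2R,5S)-5',7'-dihydroxy-6,6-dimethylspiro[bicyclo[3.1.1]heptane-2,2'-chromane]-6'-yl]-3-methylbutan-1-one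
Conditions: p-TsOH·H2O (0.2 equiv), MeOH, 20–40 °C
Reagents that add atoms: none
Why: Acid-catalysed acetal exchange with methanol removes both MOM groups, which are activated by the flanking chelating ketone, under conditions too mild to ionise the tertiary spiro ether.

Step 8
Reactants: 16 1-[(1R,2R,5S)-5',7'-dihydroxy-6,6-dimethylspiro[bicyclo[3.1.1]heptane-2,2'-chromane]-6'-yl]-3-methylbutan-1-one
Product: 18 euglobal G3, via iminium chloride 17 (not isolated)
Conditions: POCl3 (1.5 equiv), DMF (3 equiv), EtOAc, 0 to 20 °C; then H2O, 40 °C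
Reagents that add atoms: N,N-dimethylformamide, CN(C)C=O; water, O
Why: Vilsmeier–Haack formylation attacks C8, the only unsubstituted ring carbon, which is activated by the ortho hydroxyl and the ring oxygen, and hydrolysis of iminium salt 17 gives the aldehyde without touching any stereocentre.

Compound list
1 | (1R,5S)-(+)-nopinone, (1R,5S)-6,6-dimethylbicyclo[3.1.1]heptan-2-one | O=C1CC[C@H]2C[C@@H]1C2(C)C | starting material
2 | nopinone N-tosylhydrazone, N'-[(1R,5S)-6,6-dimethylbicyclo[3.1.1]heptan-2-ylidene]-4-methylbenzenesulfonohydrazide | Cc1ccc(cc1)S(=O)(=O)NN=C1CC[C@H]2C[C@@H]1C2(C)C | intermediate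
3 | phloroglucinol, benzene-1,3,5-triol | Oc1cc(O)cc(O)c1 | starting material
4 | vinyl bromide, bromoethene | C=CBr | starting material
5 | (1R,5S)-2-diazo-6,6-dimethylbicyclo[3.1.1]heptane | [N-]=[N+]=C1CC[C@H]2C[C@@H]1C2(C)C | intermediate
6 | allylpalladium bromide from vinyl migration to the carbene (drawn as the σ-allyl form; phosphine ligands omitted) | Br[Pd]CC=C1CC[C@H]2C[C@@H]1C2(C)C | intermediate
7 | 2-[2-((1R,5S)-6,6-dimethylbicyclo[3.1.1]heptan-2-ylidene)ethyl]benzene-1,3,5-triol | Oc1cc(O)c(CC=C2CC[C@H]3C[C@@H]2C3(C)C)c(O)c1 | intermediate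
8 | vinyl o-quinone methide, 6-[2-((1R,5S)-6,6-dimethylbicyclo[3.1.1]heptan-2-ylidene)ethylidene]-3,5-dihydroxycyclohexa-2,4-dien-1-one | O=C1C=C(O)C=C(O)C1=CC=C1CC[C@H]2C[C@@H]1C2(C)C | intermediate
9 | (1R,2R,5S)-6,6-dimethylspiro[bicyclo[3.1.1]heptane-2,2'-chromene]-5',7'-diol (ring oxygen anti to the gem-dimethyl bridge) | Oc1cc2c(c(O)c1)C=C[C@@]1(CC[C@H]3C[C@@H]1C3(C)C)O2 | intermediate
10 | (1R,2R,5S)-6,6-dimethylspiro[bicyclo[3.1.1]heptane-2,2'-chromane]-5',7'-diol | Oc1cc2c(c(O)c1)CC[C@@]1(CC[C@H]3C[C@@H]1C3(C)C)O2 | intermediate
11 | (1R,2R,5S)-5',7'-bis(methoxymethoxy)-6,6-dimethylspiro[bicyclo[3.1.1]heptane-2,2'-chromane] | COCOc1cc2c(c(OCOC)c1)CC[C@@]1(CC[C@H]3C[C@@H]1C3(C)C)O2 | intermediate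
12 | N-methoxy-N,3-dimethylbutanamide | CC(C)CC(=O)N(C)OC | starting material
13 | 6'-lithio derivative of 11 | [Li]c1c(OCOC)cc2c(c1OCOC)CC[C@@]1(CC[C@H]3C[C@@H]1C3(C)C)O2 | intermediate
14 | lithium hemiaminal, tetrahedral adduct of 13 to 12 (carbinol configuration undefined) | CC(C)CC(O[Li])(N(C)OC)c1c(OCOC)cc2c(c1OCOC)CC[C@@]1(CC[C@H]3C[C@@H]1C3(C)C)O2 | intermediate
15 | 1-[(1R,2R,5S)-5',7'-bis(methoxymethoxy)-6,6-dimethylspiro[bicyclo[3.1.1]heptane-2,2'-chromane]-6'-yl]-3-methylbutan-1-one | CC(C)CC(=O)c1c(OCOC)cc2c(c1OCOC)CC[C@@]1(CC[C@H]3C[C@@H]1C3(C)C)O2 | intermediate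
16 | 1-[(1R,2R,5S)-5',7'-dihydroxy-6,6-dimethylspiro[bicyclo[3.1.1]heptane-2,2'-chromane]-6'-yl]-3-methylbutan-1-one | CC(C)CC(=O)c1c(O)cc2c(c1O)CC[C@@]1(CC[C@H]3C[C@@H]1C3(C)C)O2 | intermediate
17 | 8'-(dimethyliminiomethyl) derivative of 16, chloride salt | CC(C)CC(=O)c1c(O)c(C=[N+](C)C)c2c(c1O)CC[C@@]1(CC[C@H]3C[C@@H]1C3(C)C)O2.[Cl-] | intermediate
18 | euglobal G3, (1R,2R,5S)-5',7'-dihydroxy-6,6-dimethyl-6'-(3-methylbutanoyl)spiro[bicyclo[3.1.1]heptane-2,2'-chromane]-8'-carbaldehyde | CC(C)CC(=O)c1c(O)c(C=O)c2c(c1O)CC[C@@]1(CC[C@H]3C[C@@H]1C3(C)C)O2 | target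

Total step count: 8. Longest linear sequence: 8 steps (1 → 2 → 7 → 9 → 10 → 11 → 15 → 16 → 18).

Steps most likely to fail

Step 2 (proposed three-component coupling). The allylpalladium 6 may undergo β-hydride elimination to the 2-vinylpinene before the phenolate arrives. Incompletely ionised phenol may protonate diazoalkane 5, which would trigger cationic rearrangement of the pinane. Multiple allylation of phloroglucinol may also compete. The fallback uses known chemistry and makes the two bonds in separate operations. It sets out from 1: vinylmagnesium bromide (CeCl3, THF, −78 °C) should add anti to the gem-dimethyl bridge to give (1R,2S,5S)-6,6-dimethyl-2-vinylbicyclo[3.1.1]heptan-2-ol F1. Treatment with n-BuLi and then ClCO2Me should give its methyl carbonate F2. Tsuji–Trost C-allylation of excess 3 with F2 (Pd(PPh3)4, THF, 50 °C) should pass through the same allylpalladium, be attacked at its CH2 terminus, and come back to the route at 7.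

Step 3 (oxidative ring closure). A second electron-rich phenol may add to quinone methide 8, the phloroglucinol ring may be over-oxidised, and the acidic hydroquinone by-product may reopen the chromene and erode the facial selectivity. The fallback sets out from 7 and uses a Wacker-type aerobic cyclisation (bis(dibenzylideneacetone)palladium Pd(dba)2 5 mol %, KHCO3, air, DMSO/H2O, 60 °C; air oxidises the zerovalent precatalyst to divalent palladium). Syn-oxypalladation by the palladium-bound phenoxide from the face anti to the gem-dimethyl bridge, followed by β-hydride elimination toward C4, should give 9 directly without a quinone methide; no new compound is made.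

Step 6 (acylation of the aryllithium). The hindered aryllithium 13 may abstract a proton from the α-CH2 of amide 12 in place of adding to it, which would return 11. The fallback sets out from 11: the same lithiation followed by addition to 3-methylbutanal at −78 °C should give 1-[(1R,2R,5S)-5',7'-bis(methoxymethoxy)-6,6-dimethylspiro[bicyclo[3.1.1]heptane-2,2'-chromane]-6'-yl]-3-methylbutan-1-ol F3 as a mixture of carbinol epimers. Oxidation with Dess–Martin periodinane (CH2Cl2, 20 °C) should come back to the route at 15.

Further compounds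
F1 | step 2 | (1R,2S,5S)-6,6-dimethyl-2-vinylbicyclo[3.1.1]heptan-2-ol (hydroxyl syn to the gem-dimethyl bridge) | C=C[C@]1(CC[C@H]2C[C@@H]1C2(C)C)O
F2 | step 2 | methyl (1R,2S,5S)-6,6-dimethyl-2-vinylbicyclo[3.1.1]heptan-2-yl carbonate | C=C[C@]1(CC[C@H]2C[C@@H]1C2(C)C)OC(=O)OC
F0 | step 3 | none | none
F3 | step 6 | 1-[(1R,2R,5S)-5',7'-bis(methoxymethoxy)-6,6-dimethylspiro[bicyclo[3.1.1]heptane-2,2'-chromane]-6'-yl]-3-methylbutan-1-ol (both carbinol epimers) | CC(C)CC(O)c1c(OCOC)cc2c(c1OCOC)CC[C@@]1(CC[C@H]3C[C@@H]1C3(C)C)O2
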